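## Retrosynthetic overview
- The target comes from global desilylation of its tris-TBS ether. Ring B is bought as protocatechualdehyde.
- Rings C and A form together from one acyclic, fully substituted tetraketide tert-butyl ester. Ring C closes first (carbinol O onto the only δ-carbonyl). Ring A closes second (acylketene, C4a–C5 closure, aromatisation).
- The order of substituents along the chain fixes 8-(hydroxyalkyl) against 6-prenyl, so no chalcone and no choice between two ortho-phenols arises.
- The tetraketide comes from terminal acylation of a 3,5-diketo ester trianion with an (S)-β-silyloxyacyl thiazolidinethione. An acetate aldol sets C-2.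
- The diketo ester comes from tert-butyl acetoacetate by α-prenylation, γ-alkylation with (S)-2-isopropenyloxirane (kinetic resolution sets C-2'') and γ-acetylation.

Assumption: 3 is bought as such, and the centres α to carbonyl groups in 12–23 are epimer mixtures that vanish on aromatisation, so they are left undefined.

## Route

Step 1
Reactants: 1 3,4-dihydroxybenzaldehyde
Product: 2 3,4-bis(tert-butyldimethylsilyloxy)benzaldehyde
Conditions: TBSCl (2.5 equiv), imidazole, DMF, 23 °C
Reagents that add atoms: tert-butyldimethylsilyl chloride CC(C)(C)[Si](C)(C)Cl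
Why: Standard silyl ether protection masks both acidic phenols against the titanium enolate and the polyanion used later, and no stereocentre is involved.

Step 2
Reactants: 2 3,4-bis(tert-butyldimethylsilyloxy)benzaldehyde; 3 (R)-3-acetyl-4-benzyl-1,3-thiazolidine-2-thione
Product: 5 (4R)-4-benzyl-3-[(3S)-3-[3,4-bis(tert-butyldimethylsilyloxy)phenyl]-3-hydroxypropanoyl]-1,3-thiazolidine-2-thione, via trichlorotitanium enolate 4 (not isolated)
Conditions: TiCl4, i-Pr2NEt, CH2Cl2, −40 °C; then 2, −78 °C; aq NH4Cl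
Reagents that add atoms: none
Why: Nagao-type acetate aldol addition, in which the chelated chair transition state of the titanium enolate with the benzyl group of the (R)-auxiliary shielding one face gives the (S)-carbinol (future C-2, dr about 9:1, minor isomer removed on silica).

Step 3
Reactants: 5 (S)-aldol adduct
Product: 6 (4R)-4-benzyl-3-[(3S)-3-[3,4-bis(tert-butyldimethylsilyloxy)phenyl]-3-(triethylsilyloxy)propanoyl]-1,3-thiazolidine-2-thione
Conditions: TESOTf, 2,6-lutidine, CH2Cl2, −78→0 °C
Reagents that add atoms: triethylsilyl triflate CC[Si](CC)(CC)OS(=O)(=O)C(F)(F)F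
Why: Silyl ether formation with a non-nucleophilic base leaves the reactive thioimide intact and installs the one silyl group that mild acid later removes selectively, with C-2 untouched.

Step 4
Reactants: 7 methacrolein
Product: 8 rac-2-(prop-1-en-2-yl)oxirane
Conditions: Me3SI, NaH, DMSO/THF, 0 °C; distil
Reagents that add atoms: trimethylsulfonium iodide C[S+](C)C.[I-]
Why: Corey–Chaykovsky epoxidation, in which the unstabilised sulfonium ylide adds 1,2 to the enal and closes the terminal oxirane (racemic).

Step 5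
Reactants: 8 rac-2-(prop-1-en-2-yl)oxirane
Product: 9 (S)-2-(prop-1-en-2-yl)oxirane
Conditions: (S,S)-N,N'-bis(3,5-di-tert-butylsalicylidene)-1,2-cyclohexanediaminocobalt acetate (0.5 mol %, trivalent cobalt), H2O (0.55 equiv), neat, 0→23 °C; distil
Reagents that add atoms: none
Why: Jacobsen hydrolytic kinetic resolution, in which the (S,S)-catalyst hydrates the (R)-epoxide selectively so the volatile (S)-epoxide (future C-2'') distils off in >99% ee.

Step 6
Reactants: 10 tert-butyl acetoacetate; 11 prenyl bromide (1-bromo-3-methylbut-2-ene)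
Product: 12 tert-butyl 2-acetyl-5-methylhex-4-enoate
Conditions: K2CO3, acetone, reflux
Reagents that add atoms: none
Why: Acetoacetic ester C-alkylation with a reactive allylic bromide, giving a racemic centre that is erased on aromatisation.

Step 7
Reactants: 12 tert-butyl 2-acetyl-5-methylhex-4-enoate; 9 (S)-2-(prop-1-en-2-yl)oxirane
Product: 15 tert-butyl (6R)-6-(tert-butyldimethylsilyloxy)-7-methyl-2-(3-methylbut-2-enyl)-3-oxooct-7-enoate, via sodium lithium dianion 13 (not isolated), via alkoxide enolate 14 (not isolated)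
Conditions: NaH, THF, 0 °C; n-BuLi, 0 °C; 9, 0→23 °C; TBSOTf (1.1 equiv), −78→0 °C; aq NH4Cl
Reagents that add atoms: tert-butyldimethylsilyl triflate CC(C)(C)[Si](C)(C)OS(=O)(=O)C(F)(F)F
Why: Weiler dianion alkylation, in which the γ-carbanion opens the epoxide by SN2 attack at the unhindered CH2 so the C–O stereocentre carries over unchanged (the descriptor becomes R by priority change only), and the alkoxide is silylated before it can add to the ketone.

Step 8
Reactants: 15 keto ester from step 7; 16 N-methoxy-N-methylacetamide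
Product: 18 tert-butyl (6R)-4-acetyl-6-(tert-butyldimethylsilyloxy)-7-methyl-2-(3-methylbut-2-enyl)-3-oxooct-7-enoate, via dilithium dianion 17 (not isolated)
Conditions: LDA (2.2 equiv), THF, −78→0 °C; 16, −78→−20 °C; aq NH4Cl
Reagents that add atoms: none
Why: γ-Acylation of a β-keto ester dianion (crossed Claisen condensation) with a Weinreb amide, whose chelated adduct prevents proton exchange and over-addition, while C-6 is untouched.

Step 9
Reactants: 18 diketo ester from step 8; 6 TES-protected acyl thiazolidinethione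
Product: 20 tert-butyl (9S)-9-[3,4-bis(tert-butyldimethylsilyloxy)phenyl]-4-[(2R)-2-(tert-butyldimethylsilyloxy)-3-methylbut-3-enyl]-2-(3-methylbut-2-enyl)-3,5,7-trioxo-9-(triethylsilyloxy)nonanoate, via trilithium trianion 19 (not isolated)
Conditions: 18 (2 equiv, excess recovered), LDA (6.3 equiv), THF, −78→−10 °C; 6, −78 °C; aq NH4Cl
Reagents that add atoms: none
Why: Harris-type terminal acylation of a polyketide trianion (crossed Claisen condensation), in which the last-formed CH2 carbanion is the most nucleophilic site and displaces the very good thiazolidinethione leaving group at −78 °C faster than β-elimination, so both stereocentres pass through unchanged.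

Step 10
Reactants: 20 acyclic tetraketide
Product: 24 (2S)-2-[3,4-bis(tert-butyldimethylsilyloxy)phenyl]-8-[(2R)-2-(tert-butyldimethylsilyloxy)-3-methylbut-3-enyl]-5,7-dihydroxy-6-(3-methylbut-2-enyl)chroman-4-one, via hydroxy tetraketide 21 (not isolated), via dihydropyranone 22 (not isolated), via acylketene 23 (not isolated)
Conditions: TsOH·H2O (10 mol %), toluene (0.01 M), 23 °C, 1 h; then 2,6-lutidine (15 mol %), 4 Å MS, 110 °C, 4 h
Reagents that add atoms: none
Why: Proposed new method: mild acid removes only the TES group, and the freed carbinol O cyclodehydrates onto the single carbonyl that is δ to it, which closes ring C without breaking the C-2–O bond (S retained), places the hydroxyalkyl carbon next to O-1 and blocks the 2-pyrone and 4-pyrone derailments of polyketides; on heating, the α-prenyl tert-butyl β-keto ester loses t-BuOH to an acylketene whose enol is a dienylketene, which closes C4a–C5 by 6π-electrocyclisation (or the equivalent enol C-acylation) and tautomerises to phloroglucinol ring A; the closest known reactions are acid cyclisation of δ-hydroxy-β-diketones to 2,3-dihydro-4H-pyran-4-ones, thermal acylketene generation from tert-butyl β-keto esters or dioxinones in biomimetic polyketide aromatisation, and the last stage of the Danheiser benzannulation.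

Step 11
Reactants: 24 tris-TBS flavanone
Product: 25 (2S)-2-(3,4-dihydroxyphenyl)-5,7-dihydroxy-8-[(2R)-2-hydroxy-3-methylbut-3-enyl]-6-(3-methylbut-2-enyl)chroman-4-one
Conditions: HF·pyridine, pyridine, THF, 0→23 °C
Reagents that add atoms: none
Why: Fluoride desilylation under buffered, weakly acidic conditions removes all three TBS groups without opening ring C (no chalcone, so no racemisation at C-2), ionising the allylic alcohol or cyclising the prenyl group.

## Compound list
1 | 3,4-dihydroxybenzaldehyde | O=Cc1ccc(O)c(O)c1 | starting material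
2 | 3,4-bis(tert-butyldimethylsilyloxy)benzaldehyde | O=Cc1ccc(O[Si](C)(C)C(C)(C)C)c(O[Si](C)(C)C(C)(C)C)c1 | intermediate
3 | (R)-3-acetyl-4-benzyl-1,3-thiazolidine-2-thione | CC(=O)N1[C@H](Cc2ccccc2)CSC1=S | starting material
4 | trichlorotitanium enolate of 3 | C=C(O[Ti](Cl)(Cl)Cl)N1[C@H](Cc2ccccc2)CSC1=S | intermediate
5 | (S)-aldol adduct | O[C@H](c1ccc(O[Si](C)(C)C(C)(C)C)c(O[Si](C)(C)C(C)(C)C)c1)CC(=O)N1[C@H](Cc2ccccc2)CSC1=S | intermediate
6 | TES ether of 5 | CC[Si](CC)(CC)O[C@H](c1ccc(O[Si](C)(C)C(C)(C)C)c(O[Si](C)(C)C(C)(C)C)c1)CC(=O)N1[C@H](Cc2ccccc2)CSC1=S | intermediate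
7 | methacrolein | C=C(C)C=O | starting material
8 | rac-2-(prop-1-en-2-yl)oxirane | C=C(C)C1CO1 | intermediate
9 | (S)-2-(prop-1-en-2-yl)oxirane | C=C(C)[C@H]1CO1 | intermediate
10 | tert-butyl acetoacetate | CC(=O)CC(=O)OC(C)(C)C | starting material
11 | prenyl bromide | CC(C)=CCBr | starting material
12 | tert-butyl 2-acetyl-5-methylhex-4-enoate | CC(=O)C(CC=C(C)C)C(=O)OC(C)(C)C | intermediate
13 | sodium lithium dianion of 12 | [Li+].[Na+].C=C([O-])C(CC=C(C)C)=C([O-])OC(C)(C)C | intermediate
14 | alkoxide enolate from opening of 9 | [Li+].[Na+].C=C(C)[C@H]([O-])CCC([O-])=C(CC=C(C)C)C(=O)OC(C)(C)C | intermediate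
15 | tert-butyl (6R)-6-(tert-butyldimethylsilyloxy)-7-methyl-2-(3-methylbut-2-enyl)-3-oxooct-7-enoate | C=C(C)[C@H](O[Si](C)(C)C(C)(C)C)CCC(=O)C(CC=C(C)C)C(=O)OC(C)(C)C | intermediate
16 | N-methoxy-N-methylacetamide | CON(C)C(C)=O | starting material
17 | dilithium dianion of 15 | [Li+].[Li+].C=C(C)[C@H](O[Si](C)(C)C(C)(C)C)CC=C([O-])C(CC=C(C)C)=C([O-])OC(C)(C)C | intermediate
18 | tert-butyl (6R)-4-acetyl-6-(tert-butyldimethylsilyloxy)-7-methyl-2-(3-methylbut-2-enyl)-3-oxooct-7-enoate | C=C(C)[C@H](O[Si](C)(C)C(C)(C)C)CC(C(C)=O)C(=O)C(CC=C(C)C)C(=O)OC(C)(C)C | intermediate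
19 | trilithium trianion of 18 | [Li+].[Li+].[Li+].C=C([O-])C(C[C@@H](O[Si](C)(C)C(C)(C)C)C(C)=C)=C([O-])C(CC=C(C)C)=C([O-])OC(C)(C)C | intermediate
20 | acyclic tetraketide tert-butyl ester (9S, side chain 2R) | CC[Si](CC)(CC)O[C@H](c1ccc(O[Si](C)(C)C(C)(C)C)c(O[Si](C)(C)C(C)(C)C)c1)CC(=O)CC(=O)C(C[C@@H](O[Si](C)(C)C(C)(C)C)C(C)=C)C(=O)C(CC=C(C)C)C(=O)OC(C)(C)C | intermediate
21 | hydroxy tetraketide | O[C@H](c1ccc(O[Si](C)(C)C(C)(C)C)c(O[Si](C)(C)C(C)(C)C)c1)CC(=O)CC(=O)C(C[C@@H](O[Si](C)(C)C(C)(C)C)C(C)=C)C(=O)C(CC=C(C)C)C(=O)OC(C)(C)C | intermediate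
22 | (2S)-2-aryl-6-substituted 2,3-dihydro-4H-pyran-4-one | O1[C@H](c2ccc(O[Si](C)(C)C(C)(C)C)c(O[Si](C)(C)C(C)(C)C)c2)CC(=O)C=C1C(C[C@@H](O[Si](C)(C)C(C)(C)C)C(C)=C)C(=O)C(CC=C(C)C)C(=O)OC(C)(C)C | intermediate
23 | acylketene | O1[C@H](c2ccc(O[Si](C)(C)C(C)(C)C)c(O[Si](C)(C)C(C)(C)C)c2)CC(=O)C=C1C(C[C@@H](O[Si](C)(C)C(C)(C)C)C(C)=C)C(=O)C(CC=C(C)C)=C=O | intermediate
24 | tris-TBS flavanone (2S, 2''R) | C=C(C)[C@H](O[Si](C)(C)C(C)(C)C)Cc1c(O)c(CC=C(C)C)c(O)c2c1O[C@H](c1ccc(O[Si](C)(C)C(C)(C)C)c(O[Si](C)(C)C(C)(C)C)c1)CC2=O | intermediate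
25 | CNP0322081.2 (2S, 2''R) | C=C(C)[C@H](O)Cc1c(O)c(CC=C(C)C)c(O)c2c1O[C@H](c1ccc(O)c(O)c1)CC2=O | target

## Step count and risks
Total step count: 11. Longest linear sequence: 7 (steps 4, 5, 7, 8, 9, 10, 11).

**Step 10 (double ring closure).** The thermal loss of t-BuOH may be slow, or water may intercept the ketene.
- The fallback sets out from 20 and comes back at 24.
- The reaction is stopped after the acid stage and dihydropyranone 22 is isolated.
- TMSOTf/2,6-lutidine exchanges its tert-butyl ester to the trimethylsilyl ester F1.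
- Oxalyl chloride with catalytic DMF converts this under neutral conditions into the acid chloride F2.
- Et3N at −20 °C dehydrochlorinates F2 to acylketene 23 far below the thermolysis temperature, and 23 closes to 24.

**Step 9 (trianion acylation).** Proton transfer or β-elimination in 6 may compete with acylation.
- The fallback sets out from 6 and 18 and comes back at 20.
- DIBAL-H reduces 6 directly to the β-silyloxy aldehyde F3.
- Trianion 19 adds to this much better electrophile in an aldol addition to give the carbinol F4 (epimers).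
- Dess–Martin periodinane oxidises F4 to 20.

**Step 7 (dianion with a vinyl epoxide and in-flask silylation).** SN2' opening or a sluggish reaction may occur.
- The fallback sets out from 9, 11 and 16 and comes back at 15. It forms the C3–C2 bond of 15 by a crossed Claisen condensation instead.
- The lithium enolate of 16 opens 9, and TBSOTf traps the alkoxide to give the silyloxy Weinreb amide F5.
- The lithium enolate of commercial tert-butyl acetate is alkylated with 11 to tert-butyl 5-methylhex-4-enoate F6.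
- The lithium enolate of F6 is acylated by F5 to give 15.

Further compounds
F1 | step 10 | trimethylsilyl ester of the dihydropyranone keto acid | O1[C@H](c2ccc(O[Si](C)(C)C(C)(C)C)c(O[Si](C)(C)C(C)(C)C)c2)CC(=O)C=C1C(C[C@@H](O[Si](C)(C)C(C)(C)C)C(C)=C)C(=O)C(CC=C(C)C)C(=O)O[Si](C)(C)C
F2 | step 10 | acid chloride of the dihydropyranone keto acid | O1[C@H](c2ccc(O[Si](C)(C)C(C)(C)C)c(O[Si](C)(C)C(C)(C)C)c2)CC(=O)C=C1C(C[C@@H](O[Si](C)(C)C(C)(C)C)C(C)=C)C(=O)C(CC=C(C)C)C(=O)Cl
F3 | step 9 | (3S)-3-[3,4-bis(tert-butyldimethylsilyloxy)phenyl]-3-(triethylsilyloxy)propanal | CC[Si](CC)(CC)O[C@H](c1ccc(O[Si](C)(C)C(C)(C)C)c(O[Si](C)(C)C(C)(C)C)c1)CC=O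
F4 | step 9 | 7-hydroxy analogue of 20 | CC[Si](CC)(CC)O[C@H](c1ccc(O[Si](C)(C)C(C)(C)C)c(O[Si](C)(C)C(C)(C)C)c1)CC(O)CC(=O)C(C[C@@H](O[Si](C)(C)C(C)(C)C)C(C)=C)C(=O)C(CC=C(C)C)C(=O)OC(C)(C)C
F5 | step 7 | (4R)-4-(tert-butyldimethylsilyloxy)-N-methoxy-N,5-dimethylhex-5-enamide | C=C(C)[C@H](O[Si](C)(C)C(C)(C)C)CCC(=O)N(C)OC
F6 | step 7 | tert-butyl 5-methylhex-4-enoate | CC(C)=CCCC(=O)OC(C)(C)C
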